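Chain numbering: C1 anisoyl carbonyl, C2 CH(Ph), C3 CH(CONHR), C4 carbonyl on ring A (the 2-hydroxy-4,6-dimethoxyphenyl ring). C1–C4, with an oxygen at each end and the amide carbon on C3, form a 1,4-diketone, which is the opened and reduced form of a furan (ring oxygen plus four carbons) bearing ring A at furan C2, the carboxamide at C3, phenyl at C4 and anisyl at C5.
Retrosynthetic cuts, in order: the choice of enantiomer at C2 (resolution) and the O-benzyl group; the C2–H and C3–H bonds (back to the C2=C3 alkene of a cis-enedione); the C1=O and C4=O bonds (back into the furan); the amide C–N bond together with the ring A O–H (back to a six-membered lactone); the furan–anisyl bond; the furan–ring A bond (through an ester tether); the furan–phenyl and furan–carboxyl bonds.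
Forward: 3,4-dibromofuran 1 is carboxylated, phenylated and brominated at C2, then esterified with 3,5-dimethoxyphenol and cyclised by intramolecular arylation. This lactone of a furo[3,2-c]chromen-4-one is the only ring formed. The anisyl group goes onto the last furan C–H, the amine opens the lactone to amide plus phenol, and benzylation gives the furan that is opened at the anode. Alkene reduction and debenzylation finish the chain.
Stereochemistry: no stereocentre exists before step 10. C2 is formed as a racemate and the (2R) series is isolated by chromatographic resolution, with the antipode racemised and recycled. C3 is labile and follows C2 under thermodynamic control.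

Key step: step 9

Assumption: C3 lies between a ketone and an amide carbonyl and epimerises readily through its enol, so the (2R,3R) arrangement of the target is taken to be the one favoured at equilibrium once C2 is (R).

Step 1
Reactants: 1 3,4-dibromofuran
Product: 3 4-bromofuran-3-carboxylic acid, via 3-bromo-4-lithiofuran 2 (not isolated)
Conditions: n-BuLi (1.05 equiv), Et2O, −78 °C; CO2 (excess), −78 °C → rt; aq. HCl
Reagents that add atoms: carbon dioxide, O=C=O
Why: Bromine–lithium exchange at one of the two equivalent C–Br bonds is fast at −78 °C, where the β-furyllithium neither eliminates nor migrates to the α position, and carboxylation of 2 supplies the carbon that becomes the amide carbonyl on chain C3.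

Step 2
Reactants: 3 4-bromofuran-3-carboxylic acid; 4 phenylboronic acid
Product: 5 4-phenylfuran-3-carboxylic acid
Conditions: Pd(PPh3)4 (5 mol%), K2CO3 (3 equiv), 1,4-dioxane/H2O 4:1, 90 °C; aq. HCl
Reagents that add atoms: none
Why: Suzuki–Miyaura coupling at the remaining β C–Br bond tolerates the carboxylate and places the phenyl group of chain C2 at a position fixed by the halide.

Step 3
Reactants: 5 4-phenylfuran-3-carboxylic acid
Product: 7 2-bromo-4-phenylfuran-3-carboxylic acid, via lithium 2-lithio-4-phenylfuran-3-carboxylate 6 (not isolated)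
Conditions: LiN(iPr)2 (2.2 equiv), THF, −78 °C; BrCCl2CCl2Br (1.2 equiv), −78 °C → rt; aq. HCl
Reagents that add atoms: 1,2-dibromotetrachloroethane, BrC(Cl)(Cl)C(Cl)(Cl)Br
Why: The lithium carboxylate directs the second deprotonation to the adjacent α carbon (carboxylate-directed lithiation of 3-furoic acids at C2), and the dianion is brominated by positive-bromine transfer, so the halogen needed for the ring A coupling is installed without electrophilic bromination.

Step 4
Reactants: 7 2-bromo-4-phenylfuran-3-carboxylic acid; 8 3,5-dimethoxyphenol
Product: 10 3,5-dimethoxyphenyl 2-bromo-4-phenylfuran-3-carboxylate, via acid chloride 9 (not isolated)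
Conditions: (COCl)2, DMF (cat.), CH2Cl2, 0 °C → rt; then 8, Et3N, DMAP (cat.), CH2Cl2, 0 °C → rt
Reagents that add atoms: none
Why: Acid chloride formation and DMAP-assisted acylation of the phenol attach ring A through an ester tether whose two ortho positions are equivalent by symmetry, and only after all bromination chemistry on the furan is finished.

Step 5
Reactants: 10 3,5-dimethoxyphenyl 2-bromo-4-phenylfuran-3-carboxylate
Product: 11 7,9-dimethoxy-3-phenyl-4H-furo[3,2-c]chromen-4-one
Conditions: Pd(OAc)2 (10 mol%), PPh3 (20 mol%), NaOAc (2 equiv), DMA, 130 °C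
Reagents that add atoms: none
Why: Zerovalent palladium inserts into the furan C2–Br bond, acetate-assisted palladation of the tethered aryl ring at the C–H ortho to the ester oxygen follows, and reductive elimination closes the six-membered lactone (intramolecular direct arylation through an ester tether); either ortho position gives the same product, which fixes the 2-oxy-4,6-dimethoxy pattern of ring A and avoids an intermolecular coupling of a doubly ortho-substituted aryl partner.

Step 6
Reactants: 11 7,9-dimethoxy-3-phenyl-4H-furo[3,2-c]chromen-4-one; 12 4-bromoanisole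
Product: 13 7,9-dimethoxy-2-(4-methoxyphenyl)-3-phenyl-4H-furo[3,2-c]chromen-4-one
Conditions: Pd(OAc)2 (2 mol%), KOAc (2 equiv), DMA, 140 °C
Reagents that add atoms: none
Why: Direct C–H arylation by acetate-assisted concerted metalation–deprotonation takes place at the only furan C–H left (C2 of the furochromenone, α to the ring oxygen), while the ring A hydrogens, each flanked by two substituents, should not compete.

Step 7
Reactants: 13 7,9-dimethoxy-2-(4-methoxyphenyl)-3-phenyl-4H-furo[3,2-c]chromen-4-one; 14 N-(4-aminobutyl)benzamide
Product: 16 N-(4-benzamidobutyl)-2-(2-hydroxy-4,6-dimethoxyphenyl)-5-(4-methoxyphenyl)-4-phenylfuran-3-carboxamide, via dimethylaluminium amide 15 (not isolated)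
Conditions: AlMe3 (3 equiv), 14 (1.5 equiv), CH2Cl2, 0 °C → rt; then 13, toluene, 60 °C; cold 1 M HCl
Reagents that add atoms: none
Why: The aluminium amide adds to the lactone carbonyl and the ring A oxygen leaves as an aluminium phenoxide (AlMe3-mediated aminolysis of a lactone, Weinreb type), which delivers the side-chain amide and the ortho phenol in one operation; the benzamide N–H only consumes AlMe3.

Step 8
Reactants: 16 N-(4-benzamidobutyl)-2-(2-hydroxy-4,6-dimethoxyphenyl)-5-(4-methoxyphenyl)-4-phenylfuran-3-carboxamide
Product: 17 N-(4-benzamidobutyl)-2-[2-(benzyloxy)-4,6-dimethoxyphenyl]-5-(4-methoxyphenyl)-4-phenylfuran-3-carboxamide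
Conditions: BnBr (1.3 equiv), K2CO3 (2 equiv), DMF, rt
Reagents that add atoms: benzyl bromide, BrCc1ccccc1
Why: Williamson etherification of the phenoxide, the only site that K2CO3 deprotonates, masks the phenol, which would otherwise be oxidised at the anode, add to the enedione or re-close the lactone.

Step 9
Reactants: 17 N-(4-benzamidobutyl)-2-[2-(benzyloxy)-4,6-dimethoxyphenyl]-5-(4-methoxyphenyl)-4-phenylfuran-3-carboxamide
Product: 19 (E)-N-(4-benzamidobutyl)-2-[2-(benzyloxy)-4,6-dimethoxybenzoyl]-4-(4-methoxyphenyl)-4-oxo-3-phenylbut-2-enamide (both aroyl groups on the same side of the alkene), via bis-ketal 18 (not isolated)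
Conditions: undivided cell, graphite anode, Pt cathode, Et4NOTs (0.1 M), 2,6-lutidine, MeOH/MeCN 3:1, 0 °C, constant current (about 5 mA cm−2), 2.2 F mol−1; then 0.5 M aq. HCl/THF, 0 °C, dark
Reagents that add atoms: water, O
Why: The 2-aryl-5-anisylfuran is the most easily oxidised π system of 17, so it gives up an electron at the anode to a radical cation that methanol captures at a ring carbon next to oxygen, and a second electron transfer and a second methanol give the 2,5-dimethoxy-2,5-dihydrofuran 18 while H2 forms at the cathode. Dilute aqueous acid then turns both ketal carbons into carbonyl groups, which cleaves the two ring C–O bonds and leaves the former furan C3=C4 bond as the C2=C3 alkene of 19. The closest known reaction type is the anodic 2,5-dimethoxylation of furans followed by hydrolysis to cis-enediones (Clauson-Kaas type), including the oxidative opening of 2,5-diaryl- and tetraarylfurans to cis-diaroylalkenes. No ring closes and no stereocentre forms; the alkene geometry is inherited from the ring, with both aroyl groups on one side and the amide trans to the C1 ketone so that it cannot add to it. The selectivity needed is oxidation of the furan in preference to ring A, the anisyl ring and the amide N–CH2 groups, and it is secured by the lower oxidation potential of the extended furan chromophore, by keeping the ring A phenol as its benzyl ether and by stopping at about 2.2 F mol−1. Should methanol add slowly at the crowded carbon bearing ring A, water traps the cation during the work-up and the same product results.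

Step 10
Reactants: 19 (E)-N-(4-benzamidobutyl)-2-[2-(benzyloxy)-4,6-dimethoxybenzoyl]-4-(4-methoxyphenyl)-4-oxo-3-phenylbut-2-enamide
Product: 20 racemic N-(4-benzamidobutyl)-2-[2-(benzyloxy)-4,6-dimethoxybenzoyl]-4-(4-methoxyphenyl)-4-oxo-3-phenylbutanamide (C3 epimers interconverting)
Conditions: Na2S2O4 (4 equiv), NaHCO3 (8 equiv), THF/H2O 1:1, 50 °C, Ar
Reagents that add atoms: none
Why: Dithionite transfers two electrons to the electron-poor enedione (the classical dithionite reduction of unsaturated 1,4-diketones) and protonation at C2 and C3 under bicarbonate buffer gives the saturated diketone without the acid that would cyclise it back to a furan; both stereocentres arise without control, so 20 is racemic.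

Step 11
Reactants: 20 racemic N-(4-benzamidobutyl)-2-[2-(benzyloxy)-4,6-dimethoxybenzoyl]-4-(4-methoxyphenyl)-4-oxo-3-phenylbutanamide
Product: 21 racemic N-(4-benzamidobutyl)-2-(2-hydroxy-4,6-dimethoxybenzoyl)-4-(4-methoxyphenyl)-4-oxo-3-phenylbutanamide
Conditions: H2 (1 atm), 10% Pd/C, EtOAc, rt
Reagents that add atoms: none
Why: Neutral hydrogenolysis of the aryl benzyl ether over palladium should leave the aryl ketones, both amides and the C2–H untouched, and C3 is free to settle in its preferred configuration relative to C2.

Step 12
Reactants: 21 racemic N-(4-benzamidobutyl)-2-(2-hydroxy-4,6-dimethoxybenzoyl)-4-(4-methoxyphenyl)-4-oxo-3-phenylbutanamide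
Product: 22 (2R,3R)-N-(4-benzamidobutyl)-2-(2-hydroxy-4,6-dimethoxybenzoyl)-4-(4-methoxyphenyl)-4-oxo-3-phenylbutanamide (target; both descriptors are R in the chain numbering as well)
Conditions: preparative SFC, immobilised amylose tris(3,5-dimethylphenylcarbamate) phase, CO2/MeOH, 35 °C; (2S) fractions: DBU (cat.), MeCN, rt, then re-injection
Reagents that add atoms: none
Why: The two enantiomeric series differ at the slowly inverting C2 and should separate on a polysaccharide carbamate phase (chromatographic resolution of a racemate); fractions of the (2R) series are pooled because their C3 epimers interconvert through the enol, the (2S) antipode is racemised at C2 by base-mediated enolisation and resubmitted, and the (2R,3R) assignment should be confirmed by ECD or X-ray analysis.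

Compound list
1 | 3,4-dibromofuran | Brc1cocc1Br | starting material
2 | 3-bromo-4-lithiofuran | [Li]c1cocc1Br | intermediate (not isolated)
3 | 4-bromofuran-3-carboxylic acid | OC(=O)c1cocc1Br | intermediate
4 | phenylboronic acid | OB(O)c1ccccc1 | starting material
5 | 4-phenylfuran-3-carboxylic acid | OC(=O)c1cocc1-c1ccccc1 | intermediate
6 | lithium 2-lithio-4-phenylfuran-3-carboxylate | [Li]OC(=O)c1c([Li])occ1-c1ccccc1 | intermediate (not isolated)
7 | 2-bromo-4-phenylfuran-3-carboxylic acid | OC(=O)c1c(Br)occ1-c1ccccc1 | intermediate
8 | 3,5-dimethoxyphenol | COc1cc(O)cc(OC)c1 | starting material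
9 | 2-bromo-4-phenylfuran-3-carbonyl chloride | ClC(=O)c1c(Br)occ1-c1ccccc1 | intermediate (not isolated)
10 | 3,5-dimethoxyphenyl 2-bromo-4-phenylfuran-3-carboxylate | COc1cc(OC)cc(OC(=O)c2c(Br)occ2-c2ccccc2)c1 | intermediate
11 | 7,9-dimethoxy-3-phenyl-4H-furo[3,2-c]chromen-4-one | COc1cc(OC)c2c(c1)OC(=O)c1c(-c3ccccc3)coc12 | intermediate
12 | 4-bromoanisole | COc1ccc(Br)cc1 | starting material
13 | 7,9-dimethoxy-2-(4-methoxyphenyl)-3-phenyl-4H-furo[3,2-c]chromen-4-one | COc1ccc(cc1)-c1oc2c(c1-c1ccccc1)C(=O)Oc1cc(OC)cc(OC)c12 | intermediate
14 | N-(4-aminobutyl)benzamide | NCCCCNC(=O)c1ccccc1 | starting material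
15 | dimethylaluminium amide of 14 (aluminium drawn on the amine nitrogen) | C[Al](C)NCCCCNC(=O)c1ccccc1 | intermediate (not isolated)
16 | N-(4-benzamidobutyl)-2-(2-hydroxy-4,6-dimethoxyphenyl)-5-(4-methoxyphenyl)-4-phenylfuran-3-carboxamide | COc1ccc(cc1)-c1oc(-c2c(O)cc(OC)cc2OC)c(C(=O)NCCCCNC(=O)c2ccccc2)c1-c1ccccc1 | intermediate
17 | N-(4-benzamidobutyl)-2-[2-(benzyloxy)-4,6-dimethoxyphenyl]-5-(4-methoxyphenyl)-4-phenylfuran-3-carboxamide | COc1ccc(cc1)-c1oc(-c2c(OCc3ccccc3)cc(OC)cc2OC)c(C(=O)NCCCCNC(=O)c2ccccc2)c1-c1ccccc1 | intermediate
18 | N-(4-benzamidobutyl)-2-[2-(benzyloxy)-4,6-dimethoxyphenyl]-2,5-dimethoxy-5-(4-methoxyphenyl)-4-phenyl-2,5-dihydrofuran-3-carboxamide (cis/trans mixture) | COc1ccc(cc1)C2(OC)OC(OC)(c3c(OCc4ccccc4)cc(OC)cc3OC)C(C(=O)NCCCCNC(=O)c3ccccc3)=C2c2ccccc2 | intermediate (not isolated)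
19 | (E)-N-(4-benzamidobutyl)-2-[2-(benzyloxy)-4,6-dimethoxybenzoyl]-4-(4-methoxyphenyl)-4-oxo-3-phenylbut-2-enamide | COc1ccc(cc1)C(=O)/C(c1ccccc1)=C(/C(=O)NCCCCNC(=O)c1ccccc1)C(=O)c1c(OCc2ccccc2)cc(OC)cc1OC | intermediate
20 | racemic N-(4-benzamidobutyl)-2-[2-(benzyloxy)-4,6-dimethoxybenzoyl]-4-(4-methoxyphenyl)-4-oxo-3-phenylbutanamide (C3 epimers in equilibrium, hence no descriptors) | COc1ccc(cc1)C(=O)C(c1ccccc1)C(C(=O)NCCCCNC(=O)c1ccccc1)C(=O)c1c(OCc2ccccc2)cc(OC)cc1OC | intermediate
21 | racemic N-(4-benzamidobutyl)-2-(2-hydroxy-4,6-dimethoxybenzoyl)-4-(4-methoxyphenyl)-4-oxo-3-phenylbutanamide (C3 epimers in equilibrium, hence no descriptors) | COc1ccc(cc1)C(=O)C(c1ccccc1)C(C(=O)NCCCCNC(=O)c1ccccc1)C(=O)c1c(O)cc(OC)cc1OC | intermediate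
22 | (2R,3R)-N-(4-benzamidobutyl)-2-(2-hydroxy-4,6-dimethoxybenzoyl)-4-(4-methoxyphenyl)-4-oxo-3-phenylbutanamide (CNP0208962.1) | COc1ccc(C(=O)[C@@H](c2ccccc2)[C@@H](C(=O)NCCCCNC(=O)c2ccccc2)C(=O)c2c(O)cc(OC)cc2OC)cc1 | target

Total step count: 12. Longest linear sequence: 12 steps, from 1 to 22; compounds 4, 8, 12 and 14 are purchased.

Steps most likely to fail

First, step 9. Electron loss may occur from ring A or the anisyl ring instead of the furan, oxidation may run past two electrons per molecule, or trapping at the crowded carbon bearing ring A may stay incomplete. Acid used in the hydrolysis may also isomerise the cis-enedione, after which the amide nitrogen can add to the C1 carbonyl. The fallback sets out from 17 and returns to the route at 19. Sensitised photo-oxygenation (O2, methylene blue, visible light, CH2Cl2/MeOH, −78 °C) adds singlet oxygen across furan C2 and C5 in a [4+2] sense, far faster than it attacks alkoxybenzenes. This gives the furan endoperoxide N-(4-benzamidobutyl)-4-[2-(benzyloxy)-4,6-dimethoxyphenyl]-1-(4-methoxyphenyl)-6-phenyl-2,3,7-trioxabicyclo[2.2.1]hept-5-ene-5-carboxamide F1. Reduction of its O–O bond with Me2S (−78 °C → rt) collapses it to the same cis-enedione 19, so the two carbonyl groups still arise from the furan.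

Second, step 12. The stationary phase may discriminate the two enantiomeric series poorly, interconversion of C3 epimers and keto–enol forms during elution may broaden the peaks, and configuration at C2 may erode if fractions stand in protic or basic media. The fallback sets out from 21 and returns at 22. Acylation of the ring A phenol with (1S,4R)-camphanic chloride (Et3N, DMAP, CH2Cl2, 0 °C) gives two diastereomers separable on silica or by crystallisation: the O-[(1S,4R)-camphanoyl] ester of the (2R,3R) compound F2 and the O-[(1S,4R)-camphanoyl] ester of the (2S,3S) compound F3. Brief methanolysis of the aryl ester in F2 (K2CO3, MeOH, 0 °C) then releases 22.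

Third, step 10. Electron transfer to the crowded tetrasubstituted alkene may be slow, sulfur nucleophiles may add to the enedione, or the reduced, still enolised material may cyclodehydrate back to furan 17 if the medium turns acidic. The fallback sets out from 19 and returns at 21, by-passing 20. Catalytic hydrogenation (H2, 10% Pd/C, EtOAc, rt) saturates the alkene by syn addition on the metal surface, which leads from the (E)-alkene to the (2R*,3R*) pair, and cleaves the benzyl ether in the same operation. No compound outside the list is formed (entry F0).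

Further compounds
F1 | step 9 | N-(4-benzamidobutyl)-4-[2-(benzyloxy)-4,6-dimethoxyphenyl]-1-(4-methoxyphenyl)-6-phenyl-2,3,7-trioxabicyclo[2.2.1]hept-5-ene-5-carboxamide | COc1ccc(cc1)C12OOC(O1)(c1c(OCc3ccccc3)cc(OC)cc1OC)C(C(=O)NCCCCNC(=O)c1ccccc1)=C2c1ccccc1
F2 | step 12 | O-[(1S,4R)-camphanoyl] ester (at the ring A phenol) of the (2R,3R) compound 22 | COc1ccc(C(=O)[C@@H](c2ccccc2)[C@@H](C(=O)NCCCCNC(=O)c2ccccc2)C(=O)c2c(OC(=O)[C@@]34CC[C@@](C)(C(=O)O3)C4(C)C)cc(OC)cc2OC)cc1
F3 | step 12 | O-[(1S,4R)-camphanoyl] ester (at the ring A phenol) of the (2S,3S) enantiomer of 22 | COc1ccc(C(=O)[C@H](c2ccccc2)[C@H](C(=O)NCCCCNC(=O)c2ccccc2)C(=O)c2c(OC(=O)[C@@]34CC[C@@](C)(C(=O)O3)C4(C)C)cc(OC)cc2OC)cc1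
F0 | step 10 | none | none
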